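**Retrosynthetic overview**
1. Feature: ring B (C5–C10) carries the C8 methyl on the C7=C8 alkene and C4 on C5 in the pattern of carvone's methyl enone and isopropenyl group, and C4 is a gem-dimethyl carbon next to oxygenated C3. (S)-Carvone therefore serves as ring B, and C3–C4 is the ring A bond to make.
2. Ring order: ring B from the chiral pool, with quaternary C10 set by methylation and then allylation anti to the isopropenyl group and the allyl group converted to 2-cyanoethyl. Ring A is closed second by hydrogen-atom-transfer radical addition of C4 to the nitrile carbon C3.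
3. Side chain: C9=O becomes the C9=C11 methylene; 9-BBN sets C9–H, and the C11–B bond is homologated with bromoacetate (C12, C13). The C13 aldehyde gives the C13≡C14 alkyne, and methylalumination–formaldehyde gives the 13E allylic alcohol (C16, C15).
4. C3: the ketone is masked as a dioxolane while the enone is converted, then reduced to the axial alcohol with KB(sBu)3H.
5. End: C15–OH is esterified with (S)-3-methylpentanoic acid, and C3–OH opens Meldrum's acid to the malonic half-ester.

Key step: step 5

Remark: labdane numbering is used for the bicyclic compounds (carvone C1, C2, C3, C4, C5, C6 and its isopropenyl carbon become C9, C8, C7, C6, C5, C10 and C4). The SMILES is read as the ent-labdane series: C5–H anti to the C10 methyl, C9 chain syn to it, C3–O axial and anti to it.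

**Route**

Step 1
Reactants: 1 (S)-carvone
Product: 3 6-methylcarvone (5S; C6 epimers), via lithium enolate 2 (not isolated)
Conditions: LiN(iPr)2, THF, −78 °C; then MeI, −78 → 0 °C
Reagents that add atoms: methyl iodide, CI
Why: Kinetic deprotonation of the cross-conjugated enone at C6 and SN2 methylation of the enolate; the new C6 centre need not be controlled because step 2 planarises it again.

Step 2
Reactants: 3 6-methylcarvone
Product: 5 (5R,6R)-6-allyl-6-methylcarvone, via lithium enolate 4 (not isolated)
Conditions: LiN(iPr)2, THF, −78 → −20 °C; then allyl bromide, −78 °C → rt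
Reagents that add atoms: allyl bromide, C=CCBr
Why: Enolate alkylation in which the tetrasubstituted C6 enolate should take up the allyl group on the face anti to the neighbouring isopropenyl group, which sets the quaternary carbon (later C10) with the chain trans to the isopropenyl group.

Step 3
Reactants: 5 (5R,6R)-6-allyl-6-methylcarvone
Product: 7 (5R,6R)-6-(3-hydroxypropyl)-6-methylcarvone, via alkyl(disiamyl)borane 6 (not isolated)
Conditions: (Me2CHCHMe)2BH (made in situ from BH3·THF and 2-methyl-2-butene), THF, 0 °C; then NaBO3·4H2O, H2O, rt
Reagents that add atoms: sodium perborate, [Na+].[O-]B1OO1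
Why: Anti-Markovnikov hydroboration–oxidation in which the bulky dialkylborane should pick the monosubstituted allyl alkene over the hindered 1,1-disubstituted isopropenyl group and the hindered enone carbonyl, and perborate oxidises the C–B bond without the enone epoxidation that alkaline peroxide would risk.

Step 4
Reactants: 7 (5R,6R)-6-(3-hydroxypropyl)-6-methylcarvone
Product: 10 (5R,6R)-6-(2-cyanoethyl)-6-methylcarvone, via aldehyde 8 (not isolated), via aldimine 9 (not isolated)
Conditions: TEMPO (cat.), PhI(OAc)2, NH4OAc, MeCN/H2O, rt
Reagents that add atoms: ammonium acetate, [NH4+].CC(=O)[O-]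
Why: One-pot oxidative conversion of a primary alcohol into a nitrile (oxoammonium oxidation to the aldehyde, condensation with ammonia, second oxidation of the aldimine), to which the enone and the isopropenyl group should be inert.

Step 5
Reactants: 10 (5R,6R)-6-(2-cyanoethyl)-6-methylcarvone
Product: 12 trans-fused bicyclic 3,9-dione (C9 enone with C7=C8; methyls on C4 twice and on C8 and C10), via ketimine 11 (not isolated)
Conditions: Fe(acac)3, PhSiH3, EtOH (high dilution), 60 °C, argon; then 1 M HCl, THF, rt
Reagents that add atoms: water, O
Why: The iron hydride generated from Fe(acac)3 and PhSiH3 in EtOH transfers a hydrogen atom to the terminal CH2 of the isopropenyl group (Mukaiyama-type hydrogen-atom transfer), which makes the second C4 methyl and a tertiary C4 radical. This nucleophilic radical adds to the nitrile carbon and closes ring A in the 6-exo-dig mode, forming C3–C4; the iminyl radical is reduced by divalent iron, protonated by EtOH to ketimine 11 and hydrolysed by the acid to the C3 ketone. The closest known reaction type is the iron-mediated reductive radical cyclisation of alkenyl nitriles to cyclic ketones. No stereocentre is created, since C4 becomes a gem-dimethyl carbon, and the trans ring fusion is already fixed by the anti arrangement of the C10 chain and the C5 isopropenyl group, which lets the chain reach C4 through a chair with both ring A bonds equatorial on ring B. The step needs hydrogen-atom transfer to the isopropenyl group only and ring closure before the radical is reduced: the isopropenyl group is the sole electron-rich 1,1-disubstituted alkene, the enone alkene is electron-poor, closure of the C4 radical on the enone would give a four-membered or a bridged five-membered ring, and high dilution with a low stationary hydride concentration keeps reduction and intermolecular addition to the enone slow.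

Step 6
Reactants: 12 trans-fused bicyclic 3,9-dione
Product: 13 C3 ethylene ketal of the dione (C9 enone untouched)
Conditions: TMSOCH2CH2OTMS, TMSOTf (cat.), CH2Cl2, −78 → −20 °C
Reagents that add atoms: 1,2-bis(trimethylsilyloxy)ethane, C[Si](C)(C)OCCO[Si](C)(C)C
Why: Noyori ketalisation should take the saturated C3 ketone and leave the conjugated, doubly flanked C9 enone, and the mask is needed because the ylide of step 7 would attack C3 first and because KB(sBu)3H would reduce the enone 1,4 if C3 were reduced at this stage.

Step 7
Reactants: 13 C3 ethylene ketal of the dione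
Product: 14 ketal diene with exocyclic C9=C11H2 next to C7=C8
Conditions: Ph3PCH3Br, KOtBu, toluene, 90 °C
Reagents that add atoms: methyltriphenylphosphonium bromide, C[P+](c1ccccc1)(c1ccccc1)c1ccccc1.[Br-]
Why: Wittig methylenation under the potassium tert-butoxide and hot toluene conditions that serve for hindered ketones, on an enone that has no hydrogen on C10 to enolise.

Step 8
Reactants: 14 ketal diene
Product: 16 ketal ethyl ester with C9–CH2CH2CO2Et (C9–H anti to the C10 methyl), via B-alkyl-9-BBN 15 (not isolated)
Conditions: 9-BBN, THF, rt → 50 °C; then BrCH2CO2Et, KOtBu, tBuOH/THF, 0 °C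
Reagents that add atoms: ethyl bromoacetate, CCOC(=O)CBr
Why: 9-BBN should add only to the exocyclic C9=C11 bond, with boron on C11 and hydrogen delivered to C9 from the face anti to the axial C10 methyl (this sets C9 with the chain equatorial), and the B-alkyl-9-BBN is then homologated by the Brown α-alkylation of ethyl bromoacetate (ester enolate adds to boron, the C11 group migrates 1,2 with loss of bromide), which makes C11–C12 without an SN2 reaction at the hindered C11.

Step 9
Reactants: 16 ketal ethyl ester
Product: 17 3-keto ethyl ester
Conditions: 1 M HCl, THF, rt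
Reagents that add atoms: water, O
Why: Acid hydrolysis of the dioxolane, which the ethyl ester and the trisubstituted C7=C8 alkene should survive at room temperature.

Step 10
Reactants: 17 3-keto ethyl ester
Product: 18 3-hydroxy ethyl ester (C3–OH axial, anti to the C10 methyl)
Conditions: KB(sBu)3H, THF, −78 °C; then H2O
Reagents that add atoms: none
Why: The bulky trialkylborohydride should attack the C3 ketone from the equatorial direction, past the C4 gem-dimethyl group, and give the axial alcohol, while no enone remains and the ester is not reduced at −78 °C.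

Step 11
Reactants: 18 3-hydroxy ethyl ester
Product: 19 3-hydroxy C13 aldehyde
Conditions: iBu2AlH (2.2 equiv), CH2Cl2, −78 °C; then aq. KNaC4H4O6 (potassium sodium tartrate)
Reagents that add atoms: none
Why: Partial reduction of the unhindered ester through the tetrahedral aluminium hemiacetal, which is stable at −78 °C, after the first equivalent has deprotonated the C3–OH.

Step 12
Reactants: 19 3-hydroxy C13 aldehyde
Product: 20 3-hydroxy terminal alkyne (C13≡C14)
Conditions: MeC(O)C(N2)P(O)(OMe)2, K2CO3, MeOH, 0 °C → rt
Reagents that add atoms: dimethyl (1-diazo-2-oxopropyl)phosphonate, COP(=O)(OC)C(=[N+]=[N-])C(C)=O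
Why: Ohira–Bestmann modification of the Seyferth–Gilbert homologation, which is mild enough for an enolisable aldehyde that has no stereocentre at its α-carbon.

Step 13
Reactants: 20 3-hydroxy terminal alkyne
Product: 22 ent-labda-7,13E-diene-3,15-diol (3-OH axial), via alkenylalane 21 (not isolated)
Conditions: Me3Al, Cp2ZrCl2 (cat.), CH2Cl2, 0 °C → rt; then nBuLi, THF, −78 °C; (CH2O)n, → rt; aqueous work-up
Reagents that add atoms: trimethylaluminium, C[Al](C)C; paraformaldehyde (reacts as formaldehyde), C=O
Why: Negishi zirconium-catalysed methylalumination adds methyl (to C13) and aluminium (to C14) syn across the terminal alkyne, and the alkenylalanate takes up formaldehyde with retention, which fixes the 13E geometry while the C3–OH rides along as its aluminium alkoxide.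

Step 14
Reactants: 22 ent-labda-7,13E-diene-3,15-diol; 23 (S)-3-methylpentanoic acid
Product: 24 15-O-[(S)-3-methylpentanoyl] diol (C3–OH free)
Conditions: DCC, DMAP (cat.), CH2Cl2, 0 °C
Reagents that add atoms: (S)-3-methylpentanoic acid 23, CC[C@H](C)CC(=O)O
Why: Steglich esterification in which the primary allylic C15–OH should be acylated far faster than the axial C3–OH next to the C4 gem-dimethyl group, and the β-stereocentre of the acid cannot epimerise.

Step 15
Reactants: 24 15-O-[(S)-3-methylpentanoyl] diol; 25 Meldrum's acid
Product: 26 target CNP0234792.1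
Conditions: toluene, 100 °C
Reagents that add atoms: Meldrum's acid 25, CC1(C)OC(=O)CC(=O)O1
Why: Thermal alcoholysis of Meldrum's acid (the alcohol opens the dioxanedione and acetone is lost) gives the malonic half-ester directly as the free acid with retention at C3, a reaction that also serves for tertiary alcohols and so should serve for this hindered secondary one.

**Compound list**
1 | (S)-(+)-carvone | CC1=CC[C@@H](CC1=O)C(C)=C | starting material
2 | lithium enolate of carvone (C1–O–Li, C1=C6) | [Li]OC1=C[C@@H](C(C)=C)CC=C1C | intermediate (not isolated)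
3 | 6-methylcarvone, (5S), C6 epimers | CC1=CC[C@@H](C(C)C1=O)C(C)=C | intermediate
4 | lithium enolate of 6-methylcarvone | [Li]OC1=C(C)[C@@H](C(C)=C)CC=C1C | intermediate (not isolated)
5 | (5R,6R)-6-allyl-6-methylcarvone (allyl trans to isopropenyl) | O=C1C(C)=CC[C@H](C(C)=C)[C@@]1(C)CC=C | intermediate
6 | alkyl(disiamyl)borane from 5 | O=C1C(C)=CC[C@H](C(C)=C)[C@@]1(C)CCCB(C(C)C(C)C)C(C)C(C)C | intermediate (not isolated)
7 | (5R,6R)-6-(3-hydroxypropyl)-6-methylcarvone | O=C1C(C)=CC[C@H](C(C)=C)[C@@]1(C)CCCO | intermediate
8 | (5R,6R)-6-(3-oxopropyl)-6-methylcarvone | O=C1C(C)=CC[C@H](C(C)=C)[C@@]1(C)CCC=O | intermediate (not isolated)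
9 | aldimine of 8 | O=C1C(C)=CC[C@H](C(C)=C)[C@@]1(C)CCC=N | intermediate (not isolated)
10 | (5R,6R)-6-(2-cyanoethyl)-6-methylcarvone (cyanoethyl trans to isopropenyl) | O=C1C(C)=CC[C@H](C(C)=C)[C@@]1(C)CCC#N | intermediate
11 | trans-fused C3 ketimine of the C9 enone | O=C1C(C)=CC[C@@H]2C(C)(C)C(=N)CC[C@@]12C | intermediate (not isolated)
12 | trans-fused bicyclic 3,9-dione (ent-11-nordrim-7-ene-3,9-dione) | O=C1C(C)=CC[C@@H]2C(C)(C)C(=O)CC[C@@]12C | intermediate
13 | C3 ethylene ketal of 12 | O=C1C(C)=CC[C@@H]2C(C)(C)C3(OCCO3)CC[C@@]12C | intermediate
14 | C3 ketal, 7,9(11)-diene (exocyclic C9=C11H2) | C=C1C(C)=CC[C@@H]2C(C)(C)C3(OCCO3)CC[C@@]12C | intermediate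
15 | C11 B-alkyl-9-BBN (C9–H anti to C10 methyl) | B1(C2CCCC1CCC2)C[C@@H]3C(C)=CC[C@@H]4C(C)(C)C5(OCCO5)CC[C@@]34C | intermediate (not isolated)
16 | C3 ketal, C9–CH2CH2CO2Et ester | CCOC(=O)CC[C@@H]1C(C)=CC[C@@H]2C(C)(C)C3(OCCO3)CC[C@@]12C | intermediate
17 | 3-keto ethyl ester | CCOC(=O)CC[C@@H]1C(C)=CC[C@@H]2C(C)(C)C(=O)CC[C@@]12C | intermediate
18 | 3-hydroxy ethyl ester (OH axial, anti to C10 methyl) | CCOC(=O)CC[C@@H]1C(C)=CC[C@@H]2C(C)(C)[C@@H](O)CC[C@@]12C | intermediate
19 | 3-hydroxy C13 aldehyde | O=CCC[C@@H]1C(C)=CC[C@@H]2C(C)(C)[C@@H](O)CC[C@@]12C | intermediate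
20 | 3-hydroxy C13≡C14 alkyne | C#CCC[C@@H]1C(C)=CC[C@@H]2C(C)(C)[C@@H](O)CC[C@@]12C | intermediate
21 | (E)-alkenyl(dimethyl)alane, C3–O–AlMe2 | C[Al](C)/C=C(\C)CC[C@@H]1C(C)=CC[C@@H]2C(C)(C)[C@@H](O[Al](C)C)CC[C@@]12C | intermediate (not isolated)
22 | ent-labda-7,13E-diene-3,15-diol (3-OH axial) | OC/C=C(\C)CC[C@@H]1C(C)=CC[C@@H]2C(C)(C)[C@@H](O)CC[C@@]12C | intermediate
23 | (S)-3-methylpentanoic acid | CC[C@H](C)CC(=O)O | starting material
24 | 15-O-[(S)-3-methylpentanoyl] derivative of 22 | CC[C@H](C)CC(=O)OC/C=C(\C)CC[C@@H]1C(C)=CC[C@@H]2C(C)(C)[C@@H](O)CC[C@@]12C | intermediate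
25 | Meldrum's acid | CC1(C)OC(=O)CC(=O)O1 | starting material
26 | CNP0234792.1: 3-(hydrogen malonate) 15-[(S)-3-methylpentanoate] of 22; (3S,5S,9R,10S,13E) in labdane numbering | CC[C@H](C)CC(=O)OC/C=C(\C)CC[C@@H]1C(C)=CC[C@@H]2C(C)(C)[C@@H](OC(=O)CC(=O)O)CC[C@@]12C | target

**Totals and risks**
Total step count: 15. Longest linear sequence: 15 steps from (S)-carvone; acid 23 and Meldrum's acid 25 are bought.

Steps most likely to fail:

Step 5. The C4 radical may be reduced before it closes on the nitrile (net hydrogenation of the isopropenyl group), or hydrogen-atom transfer may also reach the enone. Fallback: the radical is generated by halogen abstraction instead of hydrogen-atom transfer. It sets out from nitrile 10: HBr in AcOH at 0 °C should add in the Markovnikov sense to the isopropenyl group and give the tertiary bromide F1. Slow addition of Bu3SnH with AIBN in benzene at 80 °C then forms the same C4 radical, which closes 6-exo on the nitrile to ketimine 11. Acid work-up returns to dione 12.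

Step 8. The 1,2-migration of the β-branched C11 group from boron to the bromoacetate carbon may be slow, so that protodeboronation or simple oxidation of the borane takes over. Fallback: the C11–C12 bond is made by SN2 alkylation with a soft nucleophile. It sets out from diene 14: borane 15 is oxidised with NaOH/H2O2 to the C11 alcohol F2. I2, PPh3 and imidazole give the C11 iodide F3. NaH and diethyl malonate in DMF at 70 °C give the malonate F4, and Krapcho dealkoxycarbonylation (LiCl, wet DMSO, 150 °C) returns to ester 16.

Step 7. The basic ylide may deprotonate the enone at C6 instead of adding to the hindered C9 carbonyl, so that methylenation stalls or the alkene drifts out of conjugation. Fallback: addition–elimination with a small, weakly basic nucleophile. It sets out from ketal enone 13: LiCH2SiMe3 with CeCl3 in THF at −78 °C should add 1,2 to C9 and give the β-hydroxysilane F5 (C9 configuration of no consequence). KH in THF then effects the Peterson elimination and comes back at diene 14.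

**Further compounds**
F1 | step 5 | tertiary bromide: (5S,6R)-5-(2-bromopropan-2-yl)-6-(2-cyanoethyl)-2,6-dimethylcyclohex-2-en-1-one | O=C1C(C)=CC[C@H](C(C)(C)Br)[C@@]1(C)CCC#N
F2 | step 8 | C3 ketal C11 alcohol (C9–CH2OH, cis to C10 methyl) | OC[C@@H]1C(C)=CC[C@@H]2C(C)(C)C3(OCCO3)CC[C@@]12C
F3 | step 8 | C3 ketal C11 iodide | IC[C@@H]1C(C)=CC[C@@H]2C(C)(C)C3(OCCO3)CC[C@@]12C
F4 | step 8 | diethyl C11-alkylmalonate (C3 ketal) | CCOC(=O)C(C[C@@H]1C(C)=CC[C@@H]2C(C)(C)C3(OCCO3)CC[C@@]12C)C(=O)OCC
F5 | step 7 | C9 β-hydroxysilane: 9-hydroxy-9-(trimethylsilylmethyl) C3 ketal | C[Si](C)(C)CC1(O)C(C)=CC[C@@H]2C(C)(C)C3(OCCO3)CC[C@@]12C
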